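The two C5 hydroxyls are the disconnection: each lies peri to the C4 carbonyl of its pyranone ring C, so the ketone itself can direct their late installation. Stripped of them, each ring A has one oxygen ortho to the acyl carbon, so both pyranones close unambiguously and gallacetophenone fixes the diaryl ether at C8 of unit 1. A single ruthenium-catalysed operation should then oxygenate C5–H and C5''–H of a 7,7''-di-O-acetyl-5,5''-dideoxy biflavone, forming two C–O bonds and no ring. That precursor is built from an O4-benzyl, O3-aryl gallacetophenone through a chalcone closure for unit 1 and a Baker–Venkataraman sequence for unit 2.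

Key step: step 9

Remark: unit 1 is the flavone carrying the 4-methoxyphenyl group and the ether oxygen at C8; unit 2 is the flavone joined through C4 of its B ring (doubly primed locants). 4-(Benzyloxy)-2-hydroxyacetophenone is assumed to be bought as a catalogue compound.

Step 1
Reactants: 1 gallacetophenone (2,3,4-trihydroxyacetophenone)
Product: 2 4-(benzyloxy)-2,3-dihydroxyacetophenone
Conditions: BnBr (1.05 equiv), NaHCO3, DMF, 40 °C, N2
Reagents that add atoms: benzyl bromide, BrCc1ccccc1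
Why: Williamson etherification under a weak base should touch only the most acidic phenol, the 4-OH para to the acetyl group, because the 2-OH is locked in a hydrogen bond to the carbonyl and the 3-OH is less acidic.

Step 2
Reactants: 2 4-(benzyloxy)-2,3-dihydroxyacetophenone; 3 methyl 4-fluorobenzoate
Product: 4 methyl 4-[3-acetyl-6-(benzyloxy)-2-hydroxyphenoxy]benzoate
Conditions: Cs2CO3, DMSO, 100 °C, N2
Reagents that add atoms: none
Why: Nucleophilic aromatic substitution (addition–elimination) of the fluoride para to the ester by the free 3-phenoxide, the chelated 2-OH being the poorer nucleophile as in the usual O3-selective alkylation of 2,3-dihydroxyacetophenones.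

Step 3
Reactants: 4 methyl 4-[3-acetyl-6-(benzyloxy)-2-hydroxyphenoxy]benzoate; 5 4-methoxybenzaldehyde
Product: 7 4-{6-(benzyloxy)-2-hydroxy-3-[(2E)-3-(4-methoxyphenyl)prop-2-enoyl]phenoxy}benzoic acid, via keto acid 6 (not isolated)
Conditions: KOH (aq., excess), EtOH, rt; then HCl (aq.)
Reagents that add atoms: potassium hydroxide, [K+].[OH-]
Why: Claisen–Schmidt condensation in which the methyl ester is expected to be saponified first, after which the methyl ketone enolate adds to the non-enolisable aldehyde and E1cB dehydration gives the thermodynamically favoured E-enone.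

Step 4
Reactants: 7 4-{6-(benzyloxy)-2-hydroxy-3-[(2E)-3-(4-methoxyphenyl)prop-2-enoyl]phenoxy}benzoic acid
Product: 9 4-{[7-(benzyloxy)-2-(4-methoxyphenyl)-4-oxo-4H-chromen-8-yl]oxy}benzoic acid, via racemic flavanone acid 8 (not isolated)
Conditions: I2 (cat.), DMSO, 130 °C
Reagents that add atoms: none
Why: Iodine-mediated oxidative cyclisation of a 2'-hydroxychalcone, in which oxa-Michael closure through the only ortho hydroxyl gives the flavanone and iodination/HI loss with DMSO as terminal oxidant dehydrogenates it, so that the aryloxy group can only end at C8.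

Step 5
Reactants: 9 4-{[7-(benzyloxy)-2-(4-methoxyphenyl)-4-oxo-4H-chromen-8-yl]oxy}benzoic acid; 10 4-(benzyloxy)-2-hydroxyacetophenone
Product: 11 2-acetyl-5-(benzyloxy)phenyl 4-{[7-(benzyloxy)-2-(4-methoxyphenyl)-4-oxo-4H-chromen-8-yl]oxy}benzoate
Conditions: EDC·HCl, DMAP, CH2Cl2/DMF, rt
Reagents that add atoms: none
Why: Steglich esterification, in which the acylpyridinium species generated from the acid acylates the chelated phenol, the standard entry to Baker–Venkataraman substrates that avoids exposing the chromone to an acid chloride reagent.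

Step 6
Reactants: 11 2-acetyl-5-(benzyloxy)phenyl 4-{[7-(benzyloxy)-2-(4-methoxyphenyl)-4-oxo-4H-chromen-8-yl]oxy}benzoate
Product: 13 7-(benzyloxy)-8-{4-[7-(benzyloxy)-4-oxo-4H-chromen-2-yl]phenoxy}-2-(4-methoxyphenyl)-4H-chromen-4-one, via 1,3-diketone 12 (not isolated)
Conditions: t-BuOK, THF, 0 °C to rt; then AcOH, H2SO4 (cat.), 80 °C
Reagents that add atoms: none
Why: Baker–Venkataraman rearrangement (intramolecular Claisen-type acyl transfer from the ketone enolate to the ortho ester) with a non-nucleophilic base that spares the existing chromone, followed by acid-catalysed cyclodehydration through the only ortho hydroxyl to close ring C of unit 2.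

Step 7
Reactants: 13 7-(benzyloxy)-8-{4-[7-(benzyloxy)-4-oxo-4H-chromen-2-yl]phenoxy}-2-(4-methoxyphenyl)-4H-chromen-4-one
Product: 14 7-hydroxy-8-[4-(7-hydroxy-4-oxo-4H-chromen-2-yl)phenoxy]-2-(4-methoxyphenyl)-4H-chromen-4-one
Conditions: H2 (1 atm), 10% Pd/C, THF/MeOH, rt
Reagents that add atoms: none
Why: Hydrogenolysis of the two benzyl aryl ethers over Pd/C at atmospheric pressure should be much faster than reduction of the chromone C2–C3 bonds, while the methyl and diaryl ethers are inert.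

Step 8
Reactants: 14 7-hydroxy-8-[4-(7-hydroxy-4-oxo-4H-chromen-2-yl)phenoxy]-2-(4-methoxyphenyl)-4H-chromen-4-one
Product: 15 7-acetoxy-8-[4-(7-acetoxy-4-oxo-4H-chromen-2-yl)phenoxy]-2-(4-methoxyphenyl)-4H-chromen-4-one (7,7''-di-O-acetyl-5,5''-dideoxy biflavone)
Conditions: Ac2O, pyridine, DMAP (cat.), rt
Reagents that add atoms: acetic anhydride, CC(=O)OC(C)=O
Why: Nucleophile-catalysed O-acylation of the two phenols gives acetates that make both rings A electron-poor for the oxidation and are too weak as donors to compete with the ketones as directing groups.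

Step 9
Reactants: 15 7-acetoxy-8-[4-(7-acetoxy-4-oxo-4H-chromen-2-yl)phenoxy]-2-(4-methoxyphenyl)-4H-chromen-4-one
Product: 17 7-acetoxy-8-[4-(7-acetoxy-5-hydroxy-4-oxo-4H-chromen-2-yl)phenoxy]-5-hydroxy-2-(4-methoxyphenyl)-4H-chromen-4-one, via bis(trifluoroacetate) 16 (not isolated)
Conditions: [RuCl2(p-cymene)]2 (cat.), PhI(OCOCF3)2 (4 equiv), TFA/TFAA, 80 °C; then H2O
Reagents that add atoms: [bis(trifluoroacetoxy)iodo]benzene, O=C(OI(OC(=O)C(F)(F)F)c1ccccc1)C(F)(F)F; trifluoroacetic acid (trifluoroacetate pool shared with the oxidant), OC(=O)C(F)(F)F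
Why: Each C4 carbonyl should bind a cationic divalent ruthenium trifluoroacetate, carboxylate-assisted metalation–deprotonation of the peri C5–H bond gives a five-membered ruthenacycle, PhI(OCOCF3)2 oxidises it to a tetravalent ruthenium species, and C–O reductive elimination delivers the aryl trifluoroacetate of 16, which water cleaves on work-up to the hydrogen-bonded C5 phenol. The closest known reaction is the ketone-directed ortho C–H hydroxylation of aryl ketones, flavones and chromones with [RuCl2(p-cymene)]2 and hypervalent iodine oxidants in TFA/TFAA, here run once on each of two independent chromones of one molecule, in either order. No ring is closed and no stereocentre is formed. The selectivity needed is C5 over C3, C6, C8'' and the B-ring C–H bonds, and the chelate geometry secures it: only the peri C–H bond can reach a metal held by the carbonyl oxygen in a five-membered ring, and in unit 1 this position is also activated by the para C8 aryloxy group. Over-oxidation should be held back by the acetoxy and trifluoroacetoxy groups, which keep both rings A electron-poor, and by protonation of the pyranones in TFA, which deactivates the anisyl and aryloxy B rings. Any acyl exchange at O7 with the medium would be harmless, since step 10 removes every acyl group.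

Step 10
Reactants: 17 7-acetoxy-8-[4-(7-acetoxy-5-hydroxy-4-oxo-4H-chromen-2-yl)phenoxy]-5-hydroxy-2-(4-methoxyphenyl)-4H-chromen-4-one
Product: 18 5,7-dihydroxy-8-[4-(5,7-dihydroxy-4-oxo-4H-chromen-2-yl)phenoxy]-2-(4-methoxyphenyl)-4H-chromen-4-one
Conditions: K2CO3, MeOH/THF, rt; then HCl (aq.)
Reagents that add atoms: none
Why: Base-mediated transesterification (methanolysis) of the two aryl acetates, conditions under which the methyl ether, the diaryl ether and both pyranones should be stable.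

Compound list
1 | gallacetophenone (2,3,4-trihydroxyacetophenone) | CC(=O)c1ccc(O)c(O)c1O | starting material
2 | 4-(benzyloxy)-2,3-dihydroxyacetophenone | CC(=O)c1ccc(OCc2ccccc2)c(O)c1O | intermediate
3 | methyl 4-fluorobenzoate | COC(=O)c1ccc(F)cc1 | starting material
4 | methyl 4-[3-acetyl-6-(benzyloxy)-2-hydroxyphenoxy]benzoate | COC(=O)c1ccc(Oc2c(O)c(C(C)=O)ccc2OCc2ccccc2)cc1 | intermediate
5 | 4-methoxybenzaldehyde | COc1ccc(C=O)cc1 | starting material
6 | 4-[3-acetyl-6-(benzyloxy)-2-hydroxyphenoxy]benzoic acid (keto acid, not isolated) | CC(=O)c1ccc(OCc2ccccc2)c(Oc2ccc(C(=O)O)cc2)c1O | intermediate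
7 | 4-{6-(benzyloxy)-2-hydroxy-3-[(2E)-3-(4-methoxyphenyl)prop-2-enoyl]phenoxy}benzoic acid | COc1ccc(/C=C/C(=O)c2ccc(OCc3ccccc3)c(Oc3ccc(C(=O)O)cc3)c2O)cc1 | intermediate
8 | racemic 4-{[7-(benzyloxy)-2-(4-methoxyphenyl)-4-oxo-3,4-dihydro-2H-chromen-8-yl]oxy}benzoic acid (flavanone acid, not isolated) | COc1ccc(C2CC(=O)c3ccc(OCc4ccccc4)c(Oc4ccc(C(=O)O)cc4)c3O2)cc1 | intermediate
9 | 4-{[7-(benzyloxy)-2-(4-methoxyphenyl)-4-oxo-4H-chromen-8-yl]oxy}benzoic acid | COc1ccc(-c2cc(=O)c3ccc(OCc4ccccc4)c(Oc4ccc(C(=O)O)cc4)c3o2)cc1 | intermediate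
10 | 4-(benzyloxy)-2-hydroxyacetophenone | CC(=O)c1ccc(OCc2ccccc2)cc1O | starting material
11 | 2-acetyl-5-(benzyloxy)phenyl 4-{[7-(benzyloxy)-2-(4-methoxyphenyl)-4-oxo-4H-chromen-8-yl]oxy}benzoate | COc1ccc(-c2cc(=O)c3ccc(OCc4ccccc4)c(Oc4ccc(C(=O)Oc5cc(OCc6ccccc6)ccc5C(C)=O)cc4)c3o2)cc1 | intermediate
12 | 1-[4-(benzyloxy)-2-hydroxyphenyl]-3-(4-{[7-(benzyloxy)-2-(4-methoxyphenyl)-4-oxo-4H-chromen-8-yl]oxy}phenyl)propane-1,3-dione (not isolated) | COc1ccc(-c2cc(=O)c3ccc(OCc4ccccc4)c(Oc4ccc(C(=O)CC(=O)c5ccc(OCc6ccccc6)cc5O)cc4)c3o2)cc1 | intermediate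
13 | 7-(benzyloxy)-8-{4-[7-(benzyloxy)-4-oxo-4H-chromen-2-yl]phenoxy}-2-(4-methoxyphenyl)-4H-chromen-4-one | COc1ccc(-c2cc(=O)c3ccc(OCc4ccccc4)c(Oc4ccc(-c5cc(=O)c6ccc(OCc7ccccc7)cc6o5)cc4)c3o2)cc1 | intermediate
14 | 7-hydroxy-8-[4-(7-hydroxy-4-oxo-4H-chromen-2-yl)phenoxy]-2-(4-methoxyphenyl)-4H-chromen-4-one | COc1ccc(-c2cc(=O)c3ccc(O)c(Oc4ccc(-c5cc(=O)c6ccc(O)cc6o5)cc4)c3o2)cc1 | intermediate
15 | 7-acetoxy-8-[4-(7-acetoxy-4-oxo-4H-chromen-2-yl)phenoxy]-2-(4-methoxyphenyl)-4H-chromen-4-one | COc1ccc(-c2cc(=O)c3ccc(OC(C)=O)c(Oc4ccc(-c5cc(=O)c6ccc(OC(C)=O)cc6o5)cc4)c3o2)cc1 | intermediate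
16 | 7-acetoxy-8-{4-[7-acetoxy-4-oxo-5-(trifluoroacetoxy)-4H-chromen-2-yl]phenoxy}-2-(4-methoxyphenyl)-5-(trifluoroacetoxy)-4H-chromen-4-one (not isolated) | COc1ccc(-c2cc(=O)c3c(OC(=O)C(F)(F)F)cc(OC(C)=O)c(Oc4ccc(-c5cc(=O)c6c(OC(=O)C(F)(F)F)cc(OC(C)=O)cc6o5)cc4)c3o2)cc1 | intermediate
17 | 7-acetoxy-8-[4-(7-acetoxy-5-hydroxy-4-oxo-4H-chromen-2-yl)phenoxy]-5-hydroxy-2-(4-methoxyphenyl)-4H-chromen-4-one | COc1ccc(-c2cc(=O)c3c(O)cc(OC(C)=O)c(Oc4ccc(-c5cc(=O)c6c(O)cc(OC(C)=O)cc6o5)cc4)c3o2)cc1 | intermediate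
18 | 5,7-dihydroxy-8-[4-(5,7-dihydroxy-4-oxo-4H-chromen-2-yl)phenoxy]-2-(4-methoxyphenyl)-4H-chromen-4-one | COc1ccc(-c2cc(=O)c3c(O)cc(O)c(Oc4ccc(-c5cc(=O)c6c(O)cc(O)cc6o5)cc4)c3o2)cc1 | target

Total steps: 10. Longest linear sequence: 10 steps (1 to 18); compounds 3, 5 and 10 enter as purchased materials.

Steps most likely to fail

1. Step 9. The second oxygenation may stall after the first, because C5''–H of unit 2 has no para oxygen donor and the sparingly soluble substrate must turn over the catalyst twice. Oxidative attack of PhI(OCOCF3)2 on the 4-methoxyphenyl ring is the second concern. The fallback moves O5'' into a building block, so that only one, better activated, C–H bond is left to oxygenate. It sets out from 9 and returns at 18. Steglich esterification of 9 (EDC·HCl, DMAP) with purchased 2-hydroxy-4,6-bis(benzyloxy)acetophenone F1 should give ester F2. Baker–Venkataraman rearrangement (t-BuOK, THF) to diketone F3 and acid cyclodehydration (AcOH, cat. H2SO4) should give tribenzyl biflavone F4, whose symmetric phloroglucinol ring closes without ambiguity. Hydrogenolysis (H2, Pd/C) should give triol F5, and peracetylation (Ac2O, pyridine, DMAP, 50 °C) triacetate F6. The same [RuCl2(p-cymene)]2/PhI(OCOCF3)2 hydroxylation, now needed only at C5 of unit 1, should proceed through trifluoroacetate F7 to 5-hydroxy triacetate F8. K2CO3 in MeOH then gives 18.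

2. Step 2. Substitution by the doubly ortho-flanked 3-phenoxide on a fluoroarene activated only by an ester may be slow. Arylation at the chelated O2 and air oxidation of the catechol-type dianion could then compete. The fallback replaces addition–elimination by copper-catalysed C–O cross-coupling. It sets out from 2 and returns at 4. Ullmann-type etherification of 2 with methyl 4-iodobenzoate F9 (CuI, picolinic acid, K3PO4, DMSO, 80 °C) should give 4 at lower temperature, by a mechanism that tolerates ortho-substituted phenols.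

3. Step 6. Cleavage of the aryl ester back to 9 may compete with the intramolecular acyl transfer, or the migration may stay incomplete in a poorly soluble substrate. The fallback forms the diketone by direct intermolecular C-acylation and avoids the ester altogether. It sets out from 9 and 10 and returns at 13. Acid 9 is converted with 1,1'-carbonyldiimidazole (THF, rt) into acyl imidazole F10. This is added to the lithium dianion of 10 (LiN(SiMe3)2, 3 equiv, THF, −78 °C to rt), a crossed Claisen condensation that should give diketone 12. Cyclodehydration with AcOH and cat. H2SO4 then gives 13.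

Further compounds
F1 | step 9 | 2-hydroxy-4,6-bis(benzyloxy)acetophenone (purchased) | CC(=O)c1c(O)cc(OCc2ccccc2)cc1OCc1ccccc1
F2 | step 9 | 2-acetyl-3,5-bis(benzyloxy)phenyl 4-{[7-(benzyloxy)-2-(4-methoxyphenyl)-4-oxo-4H-chromen-8-yl]oxy}benzoate | COc1ccc(-c2cc(=O)c3ccc(OCc4ccccc4)c(Oc4ccc(C(=O)Oc5cc(OCc6ccccc6)cc(OCc6ccccc6)c5C(C)=O)cc4)c3o2)cc1
F3 | step 9 | 1-[2,4-bis(benzyloxy)-6-hydroxyphenyl]-3-(4-{[7-(benzyloxy)-2-(4-methoxyphenyl)-4-oxo-4H-chromen-8-yl]oxy}phenyl)propane-1,3-dione | COc1ccc(-c2cc(=O)c3ccc(OCc4ccccc4)c(Oc4ccc(C(=O)CC(=O)c5c(O)cc(OCc6ccccc6)cc5OCc5ccccc5)cc4)c3o2)cc1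
F4 | step 9 | 7-(benzyloxy)-8-{4-[5,7-bis(benzyloxy)-4-oxo-4H-chromen-2-yl]phenoxy}-2-(4-methoxyphenyl)-4H-chromen-4-one | COc1ccc(-c2cc(=O)c3ccc(OCc4ccccc4)c(Oc4ccc(-c5cc(=O)c6c(OCc7ccccc7)cc(OCc7ccccc7)cc6o5)cc4)c3o2)cc1
F5 | step 9 | 8-[4-(5,7-dihydroxy-4-oxo-4H-chromen-2-yl)phenoxy]-7-hydroxy-2-(4-methoxyphenyl)-4H-chromen-4-one | COc1ccc(-c2cc(=O)c3ccc(O)c(Oc4ccc(-c5cc(=O)c6c(O)cc(O)cc6o5)cc4)c3o2)cc1
F6 | step 9 | 7-acetoxy-8-[4-(5,7-diacetoxy-4-oxo-4H-chromen-2-yl)phenoxy]-2-(4-methoxyphenyl)-4H-chromen-4-one | COc1ccc(-c2cc(=O)c3ccc(OC(C)=O)c(Oc4ccc(-c5cc(=O)c6c(OC(C)=O)cc(OC(C)=O)cc6o5)cc4)c3o2)cc1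
F7 | step 9 | 7-acetoxy-8-[4-(5,7-diacetoxy-4-oxo-4H-chromen-2-yl)phenoxy]-2-(4-methoxyphenyl)-5-(trifluoroacetoxy)-4H-chromen-4-one | COc1ccc(-c2cc(=O)c3c(OC(=O)C(F)(F)F)cc(OC(C)=O)c(Oc4ccc(-c5cc(=O)c6c(OC(C)=O)cc(OC(C)=O)cc6o5)cc4)c3o2)cc1
F8 | step 9 | 7-acetoxy-8-[4-(5,7-diacetoxy-4-oxo-4H-chromen-2-yl)phenoxy]-5-hydroxy-2-(4-methoxyphenyl)-4H-chromen-4-one | COc1ccc(-c2cc(=O)c3c(O)cc(OC(C)=O)c(Oc4ccc(-c5cc(=O)c6c(OC(C)=O)cc(OC(C)=O)cc6o5)cc4)c3o2)cc1
F9 | step 2 | methyl 4-iodobenzoate (purchased) | COC(=O)c1ccc(I)cc1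
F10 | step 6 | 7-(benzyloxy)-8-[4-(1H-imidazol-1-ylcarbonyl)phenoxy]-2-(4-methoxyphenyl)-4H-chromen-4-one | COc1ccc(-c2cc(=O)c3ccc(OCc4ccccc4)c(Oc4ccc(C(=O)n5ccnc5)cc4)c3o2)cc1
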